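**Plan**
- The retrosynthesis first removes three benzyl groups and cuts the O–CH3 bond at B2. It then cuts the aryl ester bond between the ring A carbonyl and O4 of ring B. This leaves two units with the same olivetolate skeleton.
- Ring B is a benzoate with the carboxyl on B1, oxygen on B2 and B4, and pentyl on B6, and ring A has the same pattern. B1, B2 and the carboxyl carbon therefore come from a malonate. B3 to B6 and the pentyl chain come from non-3-en-2-one, so the ring is cut at B1–B6 and B2–B3.
- In the forward direction, a Michael/Dieckmann annulation builds the carbocycle and dehydrogenation gives benzyl olivetolate. This compound is used twice: one part is dibenzylated and saponified to the ring A acid, and the rest serves as the ring B phenol.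
- The halves are joined at the free O4 of ring B, and the hydrogen-bonded O2 hydroxyl is then methylated. One hydrogenolysis removes all three benzyl groups.
- The target has no stereocentre. The two sp3 centres of the annulation product are racemic and disappear on aromatisation.

Key step: step 1

Remark: compound 4 is drawn as its diketo tautomer. It should exist largely as the enol (2-hydroxy-4-oxocyclohex-2-ene-1-carboxylate), which changes nothing in the route.

**Step 1**
Reactants: 1 (E)-non-3-en-2-one; 2 dibenzyl malonate
Product: 4 benzyl trans-2,4-dioxo-6-pentylcyclohexane-1-carboxylate (racemic), via Michael adduct 3 (not isolated)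
Conditions: NaH (1.1 equiv), THF, 0 °C; then 1, rt to reflux; cold 1 M HCl
Reagents that add atoms: none
Why: This is the tandem Michael addition and Dieckmann condensation long used to turn a dialkyl malonate and a beta-alkyl enone into a 6-alkyl-2,4-dioxocyclohexanecarboxylate, here run on the benzyl ester. The sodium malonate adds to the beta carbon C4 of 1 (ring bond B1–B6) to give 3, proton exchange relayed by liberated benzyl alcohol produces the methyl ketone enolate, and this carbon attacks one malonate ester carbonyl with loss of benzyloxide (ring bond B2–B3). The six-membered ring closes in a 6-(enolendo)-exo-trig acyl substitution, whereas the internal CH2 enolate could only form a four-membered ring, so ring size alone decides which enolate is productive. Conjugate addition has to win over attack at the ketone carbonyl, which the soft, stabilised malonate anion and the reversibility of carbonyl addition secure, and the released benzyloxide deprotonates the cyclic beta-diketone so that its stable enolate draws all the equilibria to 4. NaH in THF keeps benzyloxide as the only alkoxide in the flask, so no ester exchange can occur, and either of the two ester groups of 3 gives the same constitution. The centres C1 and C6 arise racemic, the acidic C1 equilibrates to place the ester trans to the pentyl group with both equatorial, and both centres are erased in step 2.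

**Step 2**
Reactants: 4 benzyl trans-2,4-dioxo-6-pentylcyclohexane-1-carboxylate
Product: 5 benzyl 2,4-dihydroxy-6-pentylbenzoate (benzyl olivetolate)
Conditions: I2 (20 mol %), DMSO, 80 °C
Reagents that add atoms: none
Why: Iodine-catalysed oxidative aromatisation with DMSO as terminal oxidant (alpha-iodination, loss of HI, tautomerisation of the dienone, reoxidation of HI by DMSO) is known for alkyl 6-alkyl-2,4-dioxocyclohexanecarboxylates, and the low standing concentration of HI should spare the benzyl ester.

**Step 3**
Reactants: 5 benzyl 2,4-dihydroxy-6-pentylbenzoate (one portion)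
Product: 6 benzyl 2,4-bis(benzyloxy)-6-pentylbenzoate
Conditions: BnBr (2.5 equiv), K2CO3, DMF, 60 °C
Reagents that add atoms: benzyl bromide, BrCc1ccccc1
Why: In this Williamson etherification the free O4 hydroxyl reacts first, and warming in DMF with excess halide also alkylates the hydrogen-bonded O2 hydroxyl.

**Step 4**
Reactants: 6 benzyl 2,4-bis(benzyloxy)-6-pentylbenzoate
Product: 7 2,4-bis(benzyloxy)-6-pentylbenzoic acid
Conditions: KOH, DMSO–H2O, 100 °C; then 1 M HCl, 0 °C
Reagents that add atoms: potassium hydroxide, [K+].[OH-]
Why: Saponification of a di-ortho-substituted benzoate succeeds with poorly solvated hydroxide in hot aqueous DMSO, the aryl benzyl ethers are inert to base, and cold acidification avoids decarboxylation of the electron-rich acid.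

**Step 5**
Reactants: 7 2,4-bis(benzyloxy)-6-pentylbenzoic acid; 5 benzyl 2,4-dihydroxy-6-pentylbenzoate (second portion)
Product: 9 benzyl 4-{[2,4-bis(benzyloxy)-6-pentylbenzoyl]oxy}-2-hydroxy-6-pentylbenzoate, via mixed trifluoroacetic anhydride 8 (not isolated)
Conditions: (CF3CO)2O, toluene, rt
Reagents that add atoms: trifluoroacetic anhydride, O=C(OC(=O)C(F)(F)F)C(F)(F)F (its CF3CO group is carried by 8 only; none of its atoms remain in 9)
Why: In this standard depside esterification through a mixed trifluoroacetic anhydride, the electron-rich hindered acid ionises easily to an acylium-type acylating agent, and only the free O4 hydroxyl of 5 reacts because the O2 hydroxyl is hydrogen-bonded to the neighbouring ester carbonyl and crowded by it.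

**Step 6**
Reactants: 9 benzyl 4-{[2,4-bis(benzyloxy)-6-pentylbenzoyl]oxy}-2-hydroxy-6-pentylbenzoate
Product: 10 benzyl 4-{[2,4-bis(benzyloxy)-6-pentylbenzoyl]oxy}-2-methoxy-6-pentylbenzoate
Conditions: MeI, K2CO3, dry acetone, 50 °C
Reagents that add atoms: methyl iodide, CI
Why: This is a Williamson O-methylation of the only hydroxyl left in the molecule, and in a dry aprotic medium with excess MeI the depside carbonyl, shielded by its two ortho substituents, should not suffer acyl transfer.

**Step 7**
Reactants: 10 benzyl 4-{[2,4-bis(benzyloxy)-6-pentylbenzoyl]oxy}-2-methoxy-6-pentylbenzoate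
Product: 11 4-[(2,4-dihydroxy-6-pentylbenzoyl)oxy]-2-methoxy-6-pentylbenzoic acid (target)
Conditions: H2 (1 atm), 10% Pd/C, EtOAc, rt
Reagents that add atoms: none
Why: Catalytic hydrogenolysis cleaves the two aryl benzyl ethers and the benzyl ester in one operation, the aryl ester link and the methyl ether have no benzylic C–O bond and stay, and the non-nucleophilic solvent excludes alcoholysis of the depside.

**Compound list**
1 | (E)-non-3-en-2-one | CCCCC/C=C/C(C)=O | starting material
2 | dibenzyl malonate | O=C(CC(=O)OCc1ccccc1)OCc1ccccc1 | starting material
3 | dibenzyl 2-(2-oxononan-4-yl)propanedioate (racemic Michael adduct, not isolated) | CCCCCC(CC(C)=O)C(C(=O)OCc1ccccc1)C(=O)OCc1ccccc1 | intermediate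
4 | benzyl trans-2,4-dioxo-6-pentylcyclohexane-1-carboxylate (racemic, one enantiomer drawn) | CCCCC[C@@H]1CC(=O)CC(=O)[C@H]1C(=O)OCc1ccccc1 | intermediate
5 | benzyl 2,4-dihydroxy-6-pentylbenzoate | CCCCCc1cc(O)cc(O)c1C(=O)OCc1ccccc1 | intermediate
6 | benzyl 2,4-bis(benzyloxy)-6-pentylbenzoate | CCCCCc1cc(OCc2ccccc2)cc(OCc2ccccc2)c1C(=O)OCc1ccccc1 | intermediate
7 | 2,4-bis(benzyloxy)-6-pentylbenzoic acid | CCCCCc1cc(OCc2ccccc2)cc(OCc2ccccc2)c1C(=O)O | intermediate
8 | 2,4-bis(benzyloxy)-6-pentylbenzoic trifluoroacetic anhydride (not isolated) | CCCCCc1cc(OCc2ccccc2)cc(OCc2ccccc2)c1C(=O)OC(=O)C(F)(F)F | intermediate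
9 | benzyl 4-{[2,4-bis(benzyloxy)-6-pentylbenzoyl]oxy}-2-hydroxy-6-pentylbenzoate | CCCCCc1cc(OCc2ccccc2)cc(OCc2ccccc2)c1C(=O)Oc1cc(O)c(C(=O)OCc2ccccc2)c(CCCCC)c1 | intermediate
10 | benzyl 4-{[2,4-bis(benzyloxy)-6-pentylbenzoyl]oxy}-2-methoxy-6-pentylbenzoate | CCCCCc1cc(OCc2ccccc2)cc(OCc2ccccc2)c1C(=O)Oc1cc(OC)c(C(=O)OCc2ccccc2)c(CCCCC)c1 | intermediate
11 | 4-[(2,4-dihydroxy-6-pentylbenzoyl)oxy]-2-methoxy-6-pentylbenzoic acid | CCCCCc1cc(O)cc(O)c1C(=O)Oc1cc(CCCCC)c(C(=O)O)c(OC)c1 | target

Total step count: 7
Longest linear sequence: 7 steps (1 to 7 in order, because compound 5 feeds both halves)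

**Steps most likely to fail**

Step 2 (aromatisation).
- Risk: The dehydrogenation may stall. The iodinated stage may be diverted by Kornblum-type oxygenation. The electron-rich ring formed may be iodinated. Acid may also strip the benzyl ester, with decarboxylation following.
- Fallback: It sets out from 4 and returns at 5, and it replaces halogenation/elimination by hydride abstraction from a masked diene.
- TMSOTf and Et3N in CH2Cl2 should convert 4 into benzyl 6-pentyl-2,4-bis(trimethylsilyloxy)cyclohexa-1,3-diene-1-carboxylate F1.
- DDQ in toluene at rt should dehydrogenate this cyclohexadiene to benzyl 6-pentyl-2,4-bis(trimethylsilyloxy)benzoate F2.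
- Dilute HCl in THF then removes both silyl groups to give 5.
- No halogen and no hydrogen halide are present, and the nucleophilic carbon between the two carbonyls is blocked from adding to the quinone.

Step 6 (methylation on the assembled depside).
- Risk: The phenoxide may take over the acyl group of a second molecule, or traces of water may cleave the aryl ester. Either process would scramble or break the depside.
- Fallback: It sets out from 5 and returns at 10, and it reverses the order of events so that the methyl ether is in place before the ester link exists.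
- TIPSCl and imidazole in CH2Cl2 at 0 °C should silylate only the free O4 hydroxyl, giving benzyl 2-hydroxy-6-pentyl-4-(triisopropylsilyloxy)benzoate F3.
- MeI and K2CO3 in acetone should give benzyl 2-methoxy-6-pentyl-4-(triisopropylsilyloxy)benzoate F4.
- TBAF buffered with AcOH in THF should release benzyl 4-hydroxy-2-methoxy-6-pentylbenzoate F5.
- F5 is then acylated with acid 7 through anhydride 8 under the conditions of step 5 and gives 10 directly.

Step 1 (annulation with the benzyl ester in an aprotic medium).
- Risk: Proton transfer and ring closure may lag behind the conjugate addition. The reaction could then stop at the open chain, revert by retro-Michael cleavage, or lose enone to self-condensation.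
- Fallback: It sets out from 1 and returns at 4. The same two bonds are formed in the matched alkoxide/alcohol medium, and the benzyl ester is installed afterwards.
- Dimethyl malonate, NaOMe and 1 in refluxing MeOH should pass through dimethyl 2-(2-oxononan-4-yl)propanedioate F6 to methyl trans-2,4-dioxo-6-pentylcyclohexane-1-carboxylate F7.
- Heating F7 with benzyl alcohol in toluene, with distillative removal of methanol, should give 4 by thermal beta-keto ester exchange through the acylketene.

**Further compounds**
F1 | step 2 | benzyl 6-pentyl-2,4-bis(trimethylsilyloxy)cyclohexa-1,3-diene-1-carboxylate (racemic) | CCCCCC1CC(O[Si](C)(C)C)=CC(O[Si](C)(C)C)=C1C(=O)OCc1ccccc1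
F2 | step 2 | benzyl 6-pentyl-2,4-bis(trimethylsilyloxy)benzoate | CCCCCc1cc(O[Si](C)(C)C)cc(O[Si](C)(C)C)c1C(=O)OCc1ccccc1
F3 | step 6 | benzyl 2-hydroxy-6-pentyl-4-(triisopropylsilyloxy)benzoate | CCCCCc1cc(O[Si](C(C)C)(C(C)C)C(C)C)cc(O)c1C(=O)OCc1ccccc1
F4 | step 6 | benzyl 2-methoxy-6-pentyl-4-(triisopropylsilyloxy)benzoate | CCCCCc1cc(O[Si](C(C)C)(C(C)C)C(C)C)cc(OC)c1C(=O)OCc1ccccc1
F5 | step 6 | benzyl 4-hydroxy-2-methoxy-6-pentylbenzoate | CCCCCc1cc(O)cc(OC)c1C(=O)OCc1ccccc1
F6 | step 1 | dimethyl 2-(2-oxononan-4-yl)propanedioate (racemic, not isolated) | CCCCCC(CC(C)=O)C(C(=O)OC)C(=O)OC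
F7 | step 1 | methyl trans-2,4-dioxo-6-pentylcyclohexane-1-carboxylate (racemic, one enantiomer drawn) | CCCCC[C@@H]1CC(=O)CC(=O)[C@H]1C(=O)OC
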